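Read winter, dusk and autumn at 8.0 min.

| setting | Sunday's | winter | dusk | autumn |
|---|---|---|---|---|
| substrate | 0.80 M | 0.80 M | 0.80 M | 0.80 M |
| partner | 0.55 M | 0.400 M | 2.00 M | 2.40 M |
| remark | run made earlier |  |  |  |
| time |  | 8.0 min | 8.0 min | 8.0 min |

- Sunday's (time / min: double product / %, single product / %): 0.667: 0.2, 2.3; 1.00: 0.4, 3.9; 2.00: 1.2, 4.4; 3.00: 1.6, 4.6; 5.00: 2.2, 3.9; 8.00: 2.7, 2.0

(readings scatter by 0.3 percentage points)



* which of these holds the largest part of the substrate at the end of winter (double product / single product / other mono adduct / substrate)
* which of these holds the largest part of the substrate at the end of dusk (double product / single product / other mono adduct / substrate)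
* which of these holds the largest part of the substrate at the end of autumn (double product / single product / other mono adduct / substrate)
* how much double product is there at the end of autumn, in percent of the substrate charged

In Sunday's run, add single and double product at 3.00 min and again at 8.00 min: the sum falls by 1.5 percentage points, so some single product leaves for a species outside these columns. Double product meanwhile gains 1.1 points. Define the fork ratio as the double product gained per point leaked, divided by the charged [partner]/[substrate]; as a reading from Sunday's run it is 1.07. Carry it to autumn, charged at [partner]/[substrate] = 3.00: my reckoning gives a ratio of 3.20 for double product per point leaked, which is a ratio and not a yield.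

The forecast gives substrate for winter, other mono adduct for dusk, double product for autumn and 58 % of double product in autumn, on the ground that “With excess partner, substrate goes to other mono adduct within a minute”.

The flask gives substrate for winter, double product for dusk, double product for autumn and 33.0 % of double product, 25 points below the forecast.

    substrate + partner → single product + by-product (k = 0.110 M⁻¹ min⁻¹)
    substrate + partner → other mono adduct + by-product (k = 0.110 M⁻¹ min⁻¹)
    substrate + single product → side product (k = 0.790 M⁻¹ min⁻¹)
    partner → decomposed reagent (k = 0.130 min⁻¹)
    partner + single product → double product + by-product (k = 0.0960 M⁻¹ min⁻¹)
    partner + other mono adduct → double product + by-product (k = 0.180 M⁻¹ min⁻¹)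

The leak is side product, and each of its percentages counts two substrate units, so autumn's 34.0 % took 17.0 % of the charge as single product. Double product forms from both mono adducts, and the ratio counts both. Autumn stands at a ratio of 1.94 for double product per point leaked, lower than the reckoned 3.20, so the fork ratio carried over from Sunday's run did not hold in autumn. Now take the neighbour flask charged with 0.48 M of substrate. Its ratio of 5.00 gives a reckoned 5.33, up 1.67-fold on autumn. That flask holds 40.8 % of double product and 24.2 % of side product, which is 3.37 per point leaked, up 1.74-fold on autumn.

(The numbers in the tables were generated by integration with constants of no real substance.)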